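**Retrosynthetic overview**
1. Both acetate C–O bonds are cut in one operation. A lipase/ruthenium dynamic kinetic asymmetric O-acetylation of stereorandom [4]-gingerdiol forms both bonds and fixes C5 (R) and C3 (S).
2. The stereorandom diol comes from racemic [4]-gingerol by an uncontrolled reduction of the C3 ketone.
3. Racemic [4]-gingerol comes from zingerone and butanal by a terminal-enolate aldol addition, the only skeletal bond made.
4. No ring is built. The arene comes intact from zingerone, and the only cycle is a transient six-membered orthoacid during the acetyl shift.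

Assumption: locants follow gingerol numbering (C1 = benzylic CH2, C3 and C5 = oxygenated carbons). The target SMILES reads as the (3S,5R) syn isomer.

**Step 1**
Reactants: 1 zingerone [4-(4-hydroxy-3-methoxyphenyl)butan-2-one]; 2 butanal
Product: 4 rac-[4]-gingerol [5-hydroxy-1-(4-hydroxy-3-methoxyphenyl)octan-3-one], via dilithio zingerone dianion 3 (not isolated)
Conditions: LiHMDS (2.2 equiv), THF, −78 °C, 1 h; 2 (1.2 equiv), −78 °C, 1 h; AcOH (2.5 equiv), −78 °C to rt
Reagents that add atoms: none
Why: The first equivalent of base gives the phenoxide and the second removes a proton kinetically from the less hindered CH3, so the terminal enolate adds to butanal (directed lithium-enolate aldol addition); C5 is left racemic because step 3 corrects it.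

**Step 2**
Reactants: 4 rac-[4]-gingerol
Product: 5 [4]-gingerdiol [1-(4-hydroxy-3-methoxyphenyl)octane-3,5-diol], all four stereoisomers
Conditions: NaBH4 (1.0 equiv), MeOH, 0 °C, 30 min; 1 M HCl to pH 6
Reagents that add atoms: none
Why: This is a plain borohydride 1,2-reduction of the ketone that leaves the phenol, aryl ether and secondary alcohol untouched, and it needs no stereocontrol because both carbinols are equilibrated in step 3.

**Step 3**
Reactants: 5 [4]-gingerdiol (stereoisomer mixture)
Product: 10 (3S,5R)-1-(4-hydroxy-3-methoxyphenyl)octane-3,5-diyl diacetate, via 5-oxo hydroxy ketone 6 (not isolated), via 5-O-monoacetate 7 (not isolated), via 3-oxo acetoxy ketone 8 (not isolated), via 3-O-monoacetate 9 (not isolated)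
Conditions: 4-ClC6H4OAc (3 equiv), Shvo's Ru dimer (4 mol %), immobilised Burkholderia cepacia lipase (Amano PS-IM), PhMe, 70 °C, Ar, 48–72 h; filter, chromatograph
Reagents that add atoms: 4-chlorophenyl acetate, CC(=O)Oc1ccc(Cl)cc1
Why: Proposed new method: a lipase/ruthenium dynamic kinetic asymmetric transformation (DYKAT) run on a 1,3-diol that has no methyl carbinol and carries a free phenol; by the Kazlauskas rule the lipase can seat only the n-propyl group of C5 in its medium pocket, so it acetylates only (5R)-OH (5 to 7) and leaves C3-OH and the phenol alone; Shvo's catalyst keeps every still-free carbinol epimerising by outer-sphere dehydrogenation/re-hydrogenation (through 6 and 8); the acetyl group then shifts from O5 to O3 through a chair 2-hydroxy-2-methyl-1,3-dioxane that is low in energy only for the syn isomer with both chains equatorial (7 to 9, locking C3 as S); the lipase acetylates the freed (5R)-OH a second time to give 10, which has no free carbinol and cannot epimerise further; because the enzyme reads C5 twice, a single mis-acylation ends in a separable anti diacetate and not in the enantiomer; the closest known reaction type is the CALB/Ru DYKAT of 1-substituted butane-1,3-diols (methyl carbinols) to syn-1,3-diacetates, and phenol tolerance is expected because the acyl donor always releases 4-chlorophenol in such runs.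

**Compound list**
1 | zingerone, 4-(4-hydroxy-3-methoxyphenyl)butan-2-one | CC(=O)CCc1ccc(O)c(OC)c1 | starting material
2 | butanal | CCCC=O | starting material
3 | dilithium phenoxide/terminal enolate of zingerone | C=C([O-])CCc1ccc([O-])c(OC)c1.[Li+].[Li+] | intermediate
4 | rac-[4]-gingerol, 5-hydroxy-1-(4-hydroxy-3-methoxyphenyl)octan-3-one | CCCC(O)CC(=O)CCc1ccc(O)c(OC)c1 | intermediate
5 | [4]-gingerdiol, 1-(4-hydroxy-3-methoxyphenyl)octane-3,5-diol, syn/anti about 1:1, each racemic | CCCC(O)CC(O)CCc1ccc(O)c(OC)c1 | intermediate
6 | 3-hydroxy-1-(4-hydroxy-3-methoxyphenyl)octan-5-one, transient ketone of C5 epimerisation | CCCC(=O)CC(O)CCc1ccc(O)c(OC)c1 | intermediate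
7 | (5R)-3-hydroxy-1-(4-hydroxy-3-methoxyphenyl)octan-5-yl acetate, C3 epimers | CCC[C@H](CC(O)CCc1ccc(O)c(OC)c1)OC(C)=O | intermediate
8 | (5R)-1-(4-hydroxy-3-methoxyphenyl)-3-oxooctan-5-yl acetate, transient ketone of C3 epimerisation | CCC[C@H](CC(=O)CCc1ccc(O)c(OC)c1)OC(C)=O | intermediate
9 | (3S,5R)-5-hydroxy-1-(4-hydroxy-3-methoxyphenyl)octan-3-yl acetate | CCC[C@H](C[C@H](CCc1ccc(O)c(OC)c1)OC(C)=O)O | intermediate
10 | (3S,5R)-1-(4-hydroxy-3-methoxyphenyl)octane-3,5-diyl diacetate (CNP0240815.1) | CCC[C@H](C[C@H](CCc1ccc(O)c(OC)c1)OC(C)=O)OC(C)=O | target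

**Totals**
Total step count: 3. Longest linear sequence: 3.

**Steps most likely to fail**

1. **Step 3 (the proposed new step).**
   - Risks:
     - The lipase may discriminate poorly when n-propyl is the "medium" group.
     - It may acetylate C3-OH directly, which would erode dr and ee.
     - Ketone 8 may lose acetic acid to give the enone.
     - The phenol may be partly O-acetylated.
   - Fallback (known chemistry): it sets out from 4 and comes back at 10.
     - Compound 4 is dehydrated (p-TsOH, PhMe, reflux) to (E)-[4]-shogaol F2.
     - Enantioselective Cu(I)/Josiphos conjugate borylation follows (B2pin2, MeOH, THF), with the ligand enantiomer chosen for 5R. It gives (5R)-1-(4-hydroxy-3-methoxyphenyl)-5-(pinacolatoboryl)octan-3-one F3.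
     - NaBO3 oxidises the C–B bond with retention to (R)-[4]-gingerol F4.
     - Narasaka–Prasad reduction (Et2BOMe, NaBH4, THF/MeOH, −78 °C) gives (3S,5R)-[4]-gingerdiol F5.
     - Ac2O/pyridine/DMAP gives the (3S,5R)-triacetate F6.
     - Pyrrolidine (1.1 equiv, MeCN, 0 °C to rt) cleaves only the aryl acetate and delivers 10.

2. **Step 1.**
   - Risks: incomplete conversion of the poorly soluble dianion, self-aldol of butanal, and retro-aldol or dehydration on work-up.
   - Fallback: acylation instead of aldol addition, setting out from 1 and coming back at 5. Claisen acylation of 1 with ethyl butyrate (NaH, 3 equiv, THF, reflux) occurs at the methyl group. It gives [4]-gingerdione F1. Excess NaBH4 (MeOH/THF, 0 °C to rt) reduces both carbonyls of F1 to 5, so 4 is bypassed.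

3. **Step 2.**
   - Risk: the basic borohydride medium can trigger retro-aldol cleavage or dehydration of 4.
   - Fallback: neutral catalytic transfer hydrogenation instead of a hydride reagent, setting out from 4 and coming back at 5. Compound 4 is heated with Shvo's catalyst in 2-propanol/toluene (70–80 °C). The volatiles are stripped, and the lipase and acyl donor of step 3 are added to the same flask. No new compound is made.

**Further compounds**
F1 | step 1 | [4]-gingerdione, 1-(4-hydroxy-3-methoxyphenyl)octane-3,5-dione | CCCC(=O)CC(=O)CCc1ccc(O)c(OC)c1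
F0 | step 2 | none | none
F2 | step 3 | (E)-[4]-shogaol, (E)-1-(4-hydroxy-3-methoxyphenyl)oct-4-en-3-one | CCC/C=C/C(=O)CCc1ccc(O)c(OC)c1
F3 | step 3 | (5R)-1-(4-hydroxy-3-methoxyphenyl)-5-(4,4,5,5-tetramethyl-1,3,2-dioxaborolan-2-yl)octan-3-one | CCC[C@H](CC(=O)CCc1ccc(O)c(OC)c1)B1OC(C)(C)C(C)(C)O1
F4 | step 3 | (R)-[4]-gingerol, (5R)-5-hydroxy-1-(4-hydroxy-3-methoxyphenyl)octan-3-one | CCC[C@H](CC(=O)CCc1ccc(O)c(OC)c1)O
F5 | step 3 | (3S,5R)-[4]-gingerdiol, (3S,5R)-1-(4-hydroxy-3-methoxyphenyl)octane-3,5-diol | CCC[C@H](C[C@H](CCc1ccc(O)c(OC)c1)O)O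
F6 | step 3 | (3S,5R)-1-(4-acetoxy-3-methoxyphenyl)octane-3,5-diyl diacetate | CCC[C@H](C[C@H](CCc1ccc(OC(C)=O)c(OC)c1)OC(C)=O)OC(C)=O
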